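Two runs stand beside our flask, and they differ in one charge.

common to all: left-handed substrate 0.80 M; right-handed substrate 0.80 M; free catalyst 2.1 mM

| charge | partner | impurity | remark | time |
|---|---|---|---|---|
| north | 2 M | 0.16 mM | run made earlier |  |
| north-east | 2 M | 0.64 mM | run made earlier |  |
| flask | 2.00 M | 0.32 mM |  | 40 h |

| run | time / h | left-handed product / % | right-handed product / % |
|---|---|---|---|
| north | 6.00 | 27.9 | 13.8 |
| north | 12.0 | 27.7 | 14.1 |
| north | 20.0 | 29.0 | 14.0 |
| north | 25.0 | 28.0 | 13.6 |
| north | 30.0 | 28.0 | 14.0 |
| north-east | 6.00 | 24.6 | 11.3 |
| north-east | 12.0 | 24.8 | 11.5 |
| north-east | 20.0 | 24.4 | 10.9 |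
| north-east | 25.0 | 24.5 | 11.7 |
| north-east | 30.0 | 24.0 | 11.4 |

(standard deviation of a reading: 0.3 percentage points)

- free catalyst is single-handed; left-handed substrate and right-handed substrate are mirror images of each other, charged as a racemate, each of them at the stated concentration
- what was read earlier has a scatter of 0.3 percentage points, one standard deviation
- on the list of suspects stand: partner + free catalyst + left-handed substrate -> free catalyst + left-handed product; partner + free catalyst + right-handed substrate -> free catalyst + right-handed product; left-handed substrate <-> right-handed substrate; partner -> decomposed reagent; free catalyst -> spent catalyst A; free catalyst + impurity -> spent catalyst B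
- an excess is the difference of the two amounts in percent of their sum
- an excess is below zero if the other one leads

- left-handed product and right-handed product together, in percent of the left-handed substrate and right-handed substrate charged together, at 40 h
- excess of left-handed product over right-handed product in the product at 40 h
- whether the exchange between left-handed substrate and right-handed substrate keeps pace with the reaction: how far the product's excess at 40 h gets from its value without exchange to its value with instant exchange (above 80% keeps pace, below 20% hardly takes part, else lags behind)

The north and north-east runs differ in impurity, 0.16 mM against 0.64 mM, and both read flat within scatter from 6.00 h on. Averaged, north holds 28.1% left-handed and 13.9% right-handed product; north-east holds 24.5% and 11.4%. North-east ends lower because its impurity can hold away 30.5% of the catalyst charge, against 7.62% in north.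

Each substrate is half the charge, so without exchange the fraction of it left is one minus twice its product's share; with exchange this is only a no-exchange fraction, not what stands in the flask. Without exchange, both substrates see the same partner and catalyst, so the logarithm of the no-exchange fraction for the left-handed substrate, divided by the logarithm of that for the right-handed, reads 2.54 in north and 2.61 in north-east. The mean of these two readings is our selectivity factor s, 2.57. The excess reads 33.8% and 36.5%, while instant exchange would hold it at (s−1)/(s+1), 44.0%, in both runs. So we expect exchange to stay far behind.

Call x the negative logarithm of the no-exchange fraction for the right-handed substrate: 0.326 in north, 0.258 in north-east. A straight line in impurity gives 0.303 for our flask at 0.32 mM. Then x and s give 13.1% right-handed and 27.1% left-handed product: our own 40.2% combined, with excess 34.8%.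

The forecast, slightly different, gives 40% (38.8% to 41%), excess 34.7% (33.4% to 36%), and hardly takes part; of the plateau it says “something, probably the catalyst, dies early”.

The flask gives 39.9%, excess 35.0%, and hardly takes part, at 9.6% of the way.

    partner + free catalyst + left-handed substrate → free catalyst + left-handed product (k = 0.274 M⁻² s⁻¹)
    partner + free catalyst + right-handed substrate → free catalyst + right-handed product (k = 0.109 M⁻² s⁻¹)
    left-handed substrate ⇌ right-handed substrate (k = 6.65 × 10⁻⁵ s⁻¹)
    partner → decomposed reagent (k = 8.62 × 10⁻⁴ s⁻¹)
    free catalyst → spent catalyst A (k = 1.80 × 10⁻⁵ s⁻¹)
    free catalyst + impurity → spent catalyst B (k = 17.8 M⁻¹ s⁻¹)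

In this flask at 4.00 h, partner stands at 0% while free catalyst stands at 65.4%. With s, its 13.0% right-handed product gives 26.9% left-handed; it holds 27.0%. The forecast's range would fail in the neighbouring flask with 3.60 mM free catalyst, which reaches 53.6%. There, s turns 18.5% right-handed product into 34.7% left-handed, and that flask holds 35.1%, with excess 30.9%.

(Readings and results come from a simulation from invented constants.)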